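**Plan**
- Retrosynthesis: first cut the two side-chain C=C bonds at C6 and C8 of ring A (cross-metathesis, back to the 6,8-diallyl triphenol 19 and 2-methyl-2-butene). Then cut the C6–CH2 and C8–CH2 bonds (double aromatic Claisen rearrangement, back to the 5,7-bis(allyl ether) 15). Last, cut the C3–C1' bond (Suzuki–Miyaura coupling of iodochromone 6 with chromenyl boronate 14).
- Forward: ring C (the pyranone) is closed first on the ring A acetophenone by enaminone formation and iodine cyclisation. Ring D (the dimethylpyran on ring B) is closed separately by propargyl Claisen rearrangement and oxa-6π ring closure. The halves are joined at C3–C1', the allyl groups move from O5/O7 to C6/C8, the silyl ether is removed, and the prenyl alkenes are made last.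
- Enabling feature: the C6 and C8 substituents of ring A are CH2–CH=C(CH3)2 chains, each ortho to a phenolic oxygen (O5, O7). Each trisubstituted alkene is what cross-metathesis of an allyl group with 2-methyl-2-butene gives, and an allyl group ortho to a phenol is what a Claisen shift of an O-allyl ether leaves. The only other alkene, C3''=C4'' of ring D, is cis, ring-bound and next to the quaternary C2'', so it stays out of the metathesis.
- Stereochemistry: the target has no stereocentre and no E/Z element to control.

Key step: step 10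

Remark: 2',4',6'-trihydroxyacetophenone and 4-bromoresorcinol are taken as the commercial entry points, and monosilylation of 4-bromoresorcinol with the bulky silyl chloride is assumed to occur at the hydroxyl para to bromine.

Step 1
Reactants: 1 2',4',6'-trihydroxyacetophenone; 2 allyl bromide
Product: 3 1-[2,4-bis(allyloxy)-6-hydroxyphenyl]ethanone
Conditions: allyl bromide (2.2 equiv), K2CO3, acetone, reflux
Reagents that add atoms: allyl bromide (2), C=CCBr
Why: Williamson etherification should alkylate two hydroxyls and leave the third, which is hydrogen-bonded to the acetyl carbonyl and far less nucleophilic under carbonate conditions, as is usual for phloroacetophenone.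

Step 2
Reactants: 3 1-[2,4-bis(allyloxy)-6-hydroxyphenyl]ethanone; 4 N,N-dimethylformamide dimethyl acetal
Product: 6 5,7-bis(allyloxy)-3-iodo-4H-chromen-4-one, via dimethylamino enone 5 (not isolated)
Conditions: 4, toluene, 100 °C; evaporate; then I2, pyridine, CHCl3, rt
Reagents that add atoms: N,N-dimethylformamide dimethyl acetal (4), COC(OC)N(C)C; iodine, II
Why: Condensation of the methyl ketone with the amide acetal gives the vinylogous amide, whose nucleophilic α-carbon should be iodinated much faster than the isolated allyl alkenes, after which the phenol adds and dimethylamine is lost (the standard enaminone route to 3-iodochromones).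

Step 3
Reactants: 7 4-bromoresorcinol
Product: 8 2-bromo-5-[(triisopropylsilyl)oxy]phenol
Conditions: TIPSCl (1.0 equiv), imidazole, CH2Cl2, −20 to 0 °C
Reagents that add atoms: triisopropylsilyl chloride, CC(C)[Si](Cl)(C(C)C)C(C)C
Why: Sterically governed monosilylation should favour the hydroxyl flanked by two hydrogens over the one that is shielded by, and hydrogen-bonded to, the ortho bromine.

Step 4
Reactants: 8 2-bromo-5-[(triisopropylsilyl)oxy]phenol; 9 3-chloro-3-methylbut-1-yne
Product: 10 1-bromo-2-[(2-methylbut-3-yn-2-yl)oxy]-4-[(triisopropylsilyl)oxy]benzene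
Conditions: 9, DBU, CuCl2·2H2O (1 mol%), MeCN, 0 °C
Reagents that add atoms: 3-chloro-3-methylbut-1-yne (9), C#CC(C)(C)Cl
Why: Copper-catalysed propargylic etherification of the tertiary propargylic chloride is the established way to make aryl 1,1-dimethylpropargyl ethers and works on ortho-substituted phenols at 0 °C, where the silyl ether is safe.

Step 5
Reactants: 10 1-bromo-2-[(2-methylbut-3-yn-2-yl)oxy]-4-[(triisopropylsilyl)oxy]benzene
Product: 12 8-bromo-2,2-dimethyl-5-[(triisopropylsilyl)oxy]-2H-chromene, via allenyl phenol 11 (not isolated)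
Conditions: PhNEt2, 185 °C
Reagents that add atoms: none
Why: The aryl propargyl ether Claisen rearrangement can reach only the one free ortho carbon (the other carries bromine), and the allenyl phenol then closes ring D by 1,5-hydrogen shift and oxa-6π-electrocyclisation, which fixes the pyran oxygen next to the future biaryl carbon.

Step 6
Reactants: 12 8-bromo-2,2-dimethyl-5-[(triisopropylsilyl)oxy]-2H-chromene
Product: 14 2-{2,2-dimethyl-5-[(triisopropylsilyl)oxy]-2H-chromen-8-yl}-4,4,5,5-tetramethyl-1,3,2-dioxaborolane, via aryllithium 13 (not isolated)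
Conditions: n-BuLi, THF, −78 °C; then 2-isopropoxy-4,4,5,5-tetramethyl-1,3,2-dioxaborolane, −78 °C to rt; H2O
Reagents that add atoms: 2-isopropoxy-4,4,5,5-tetramethyl-1,3,2-dioxaborolane, CC(C)OB1OC(C)(C)C(C)(C)O1; n-butyllithium, [Li]CCCC (supplies only the lithium of 13)
Why: Bromine–lithium exchange at −78 °C is faster than any deprotonation or addition to the chromene alkene, and trapping the aryllithium with the isopropoxy borate is a standard lithiation–borylation.

Step 7
Reactants: 6 5,7-bis(allyloxy)-3-iodo-4H-chromen-4-one; 14 2-{2,2-dimethyl-5-[(triisopropylsilyl)oxy]-2H-chromen-8-yl}-4,4,5,5-tetramethyl-1,3,2-dioxaborolane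
Product: 15 5,7-bis(allyloxy)-3-{2,2-dimethyl-5-[(triisopropylsilyl)oxy]-2H-chromen-8-yl}-4H-chromen-4-one
Conditions: PdCl2(dppf) (5 mol%), Na2CO3, 1,4-dioxane/H2O (5:1), 80 °C
Reagents that add atoms: none
Why: Suzuki–Miyaura coupling of 3-iodochromones with aryl boronates is the standard isoflavone assembly, and insertion of zerovalent palladium into the activated C3–I bond should outrun ionisation of the aryl allyl ethers, while the bidentate dppf ligand helps reductive elimination of the ortho-substituted biaryl.

Step 8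
Reactants: 15 5,7-bis(allyloxy)-3-{2,2-dimethyl-5-[(triisopropylsilyl)oxy]-2H-chromen-8-yl}-4H-chromen-4-one
Product: 18 6,8-diallyl-5,7-dihydroxy-3-{2,2-dimethyl-5-[(triisopropylsilyl)oxy]-2H-chromen-8-yl}-4H-chromen-4-one, via 8-allyl-5-allyloxy-7-hydroxy isoflavone 16 (not isolated), via 6-allyl-7-allyloxy-5-hydroxy isoflavone 17 (not isolated)
Conditions: PhNEt2, 200 °C, sealed tube
Reagents that add atoms: none
Why: In this double aromatic Claisen rearrangement the O7 allyl group has C8 as its preferred ortho site and the O5 allyl group has only C6 (its other ortho carbon is the ring-fusion carbon C4a), so either order of the two [3,3] shifts should end at the same 6,8-diallyl-5,7-diol, while the silyl ether and the thermally formed ring D tolerate the heat.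

Step 9
Reactants: 18 6,8-diallyl-5,7-dihydroxy-3-{2,2-dimethyl-5-[(triisopropylsilyl)oxy]-2H-chromen-8-yl}-4H-chromen-4-one
Product: 19 6,8-diallyl-5,7-dihydroxy-3-(5-hydroxy-2,2-dimethyl-2H-chromen-8-yl)-4H-chromen-4-one
Conditions: Bu4NF, AcOH, THF, 0 °C
Reagents that add atoms: none
Why: Fluoride cleavage of the aryl silyl ether, buffered with acetic acid so that the phenols stay protonated, leaves the allyl groups, the chromene and the pyranone untouched.

Step 10
Reactants: 19 6,8-diallyl-5,7-dihydroxy-3-(5-hydroxy-2,2-dimethyl-2H-chromen-8-yl)-4H-chromen-4-one; 20 2-methyl-2-butene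
Product: 23 Kanzonol L, via 6-allyl-8-prenyl triphenol 21 (not isolated), via 8-allyl-6-prenyl triphenol 22 (not isolated)
Conditions: RuCl2(H2IMes)(PCy3)(=CHPh) (second-generation Grubbs catalyst, 10 mol%), 1,4-benzoquinone (20 mol%), 2-methyl-2-butene/CH2Cl2 (1:1), 40 °C, sealed tube
Reagents that add atoms: 2-methyl-2-butene (20), CC=C(C)C
Why: This is an olefin cross-metathesis in which the ruthenium benzylidene loses PCy3 and the resulting alkylidene undergoes [2+2] cycloaddition with each monosubstituted allyl alkene and, in turn, with 2-methyl-2-butene, so that cycloreversion of the ruthenacyclobutanes places a CH=C(CH3)2 terminus on the C6 and C8 chains and releases propene. The closest known reaction type is the conversion of ortho-allylphenols into prenylarenes with 2-methyl-2-butene and this catalyst, which is known to tolerate free and hydrogen-bonded phenols. No ring is closed and no stereocentre is formed, and since each new alkene carries two identical methyl groups there is no E/Z question. The step needs site selectivity for the two terminal alkenes over the ring D alkene and must not consume its own products: the allyl groups are the only unhindered alkenes, the chromene alkene is cis-disubstituted, ring-bound and flanked by the quaternary C(CH3)2 carbon so that any ring-opened carbene would simply close again, and the trisubstituted prenyl products re-enter the cycle much more slowly than they form. A large excess of the volatile olefin as co-solvent should drive both sites through the mono-prenyl compounds 21 and 22, and 1,4-benzoquinone is added to suppress ruthenium hydride-mediated migration of the allyl double bonds into conjugation with ring A.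

**Compound list**
1 | 2',4',6'-trihydroxyacetophenone | CC(=O)c1c(O)cc(O)cc1O | starting material
2 | allyl bromide | C=CCBr | starting material
3 | 1-[2,4-bis(allyloxy)-6-hydroxyphenyl]ethanone | CC(=O)c1c(O)cc(OCC=C)cc1OCC=C | intermediate
4 | N,N-dimethylformamide dimethyl acetal | COC(OC)N(C)C | starting material
5 | (E)-1-[2,4-bis(allyloxy)-6-hydroxyphenyl]-3-(dimethylamino)prop-2-en-1-one (not isolated) | CN(C)/C=C/C(=O)c1c(O)cc(OCC=C)cc1OCC=C | intermediate
6 | 5,7-bis(allyloxy)-3-iodo-4H-chromen-4-one | O=c1c(I)coc2cc(OCC=C)cc(OCC=C)c12 | intermediate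
7 | 4-bromoresorcinol | Oc1ccc(Br)c(O)c1 | starting material
8 | 2-bromo-5-[(triisopropylsilyl)oxy]phenol | Oc1cc(O[Si](C(C)C)(C(C)C)C(C)C)ccc1Br | intermediate
9 | 3-chloro-3-methylbut-1-yne | C#CC(C)(C)Cl | starting material
10 | 1-bromo-2-[(2-methylbut-3-yn-2-yl)oxy]-4-[(triisopropylsilyl)oxy]benzene | C#CC(C)(C)Oc1cc(O[Si](C(C)C)(C(C)C)C(C)C)ccc1Br | intermediate
11 | 6-bromo-2-(3-methylbuta-1,2-dien-1-yl)-3-[(triisopropylsilyl)oxy]phenol (not isolated) | CC(C)=C=Cc1c(O)c(Br)ccc1O[Si](C(C)C)(C(C)C)C(C)C | intermediate
12 | 8-bromo-2,2-dimethyl-5-[(triisopropylsilyl)oxy]-2H-chromene | CC1(C)C=Cc2c(O[Si](C(C)C)(C(C)C)C(C)C)ccc(Br)c2O1 | intermediate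
13 | {2,2-dimethyl-5-[(triisopropylsilyl)oxy]-2H-chromen-8-yl}lithium (not isolated) | CC1(C)C=Cc2c(O[Si](C(C)C)(C(C)C)C(C)C)ccc([Li])c2O1 | intermediate
14 | 2-{2,2-dimethyl-5-[(triisopropylsilyl)oxy]-2H-chromen-8-yl}-4,4,5,5-tetramethyl-1,3,2-dioxaborolane | CC1(C)C=Cc2c(O[Si](C(C)C)(C(C)C)C(C)C)ccc(B3OC(C)(C)C(C)(C)O3)c2O1 | intermediate
15 | 5,7-bis(allyloxy)-3-{2,2-dimethyl-5-[(triisopropylsilyl)oxy]-2H-chromen-8-yl}-4H-chromen-4-one | O=c1c(-c2ccc(O[Si](C(C)C)(C(C)C)C(C)C)c3C=CC(C)(C)Oc23)coc2cc(OCC=C)cc(OCC=C)c12 | intermediate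
16 | 8-allyl-5-(allyloxy)-7-hydroxy-3-{2,2-dimethyl-5-[(triisopropylsilyl)oxy]-2H-chromen-8-yl}-4H-chromen-4-one (not isolated) | O=c1c(-c2ccc(O[Si](C(C)C)(C(C)C)C(C)C)c3C=CC(C)(C)Oc23)coc2c(CC=C)c(O)cc(OCC=C)c12 | intermediate
17 | 6-allyl-7-(allyloxy)-5-hydroxy-3-{2,2-dimethyl-5-[(triisopropylsilyl)oxy]-2H-chromen-8-yl}-4H-chromen-4-one (not isolated) | O=c1c(-c2ccc(O[Si](C(C)C)(C(C)C)C(C)C)c3C=CC(C)(C)Oc23)coc2cc(OCC=C)c(CC=C)c(O)c12 | intermediate
18 | 6,8-diallyl-5,7-dihydroxy-3-{2,2-dimethyl-5-[(triisopropylsilyl)oxy]-2H-chromen-8-yl}-4H-chromen-4-one | O=c1c(-c2ccc(O[Si](C(C)C)(C(C)C)C(C)C)c3C=CC(C)(C)Oc23)coc2c(CC=C)c(O)c(CC=C)c(O)c12 | intermediate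
19 | 6,8-diallyl-5,7-dihydroxy-3-(5-hydroxy-2,2-dimethyl-2H-chromen-8-yl)-4H-chromen-4-one | C=CCc1c(O)c(CC=C)c2occ(-c3ccc(O)c4c3OC(C)(C)C=C4)c(=O)c2c1O | intermediate
20 | 2-methyl-2-butene | CC=C(C)C | starting material
21 | 6-allyl-5,7-dihydroxy-3-(5-hydroxy-2,2-dimethyl-2H-chromen-8-yl)-8-(3-methylbut-2-en-1-yl)-4H-chromen-4-one (not isolated) | C=CCc1c(O)c(CC=C(C)C)c2occ(-c3ccc(O)c4c3OC(C)(C)C=C4)c(=O)c2c1O | intermediate
22 | 8-allyl-5,7-dihydroxy-3-(5-hydroxy-2,2-dimethyl-2H-chromen-8-yl)-6-(3-methylbut-2-en-1-yl)-4H-chromen-4-one (not isolated) | CC(C)=CCc1c(O)c(CC=C)c2occ(-c3ccc(O)c4c3OC(C)(C)C=C4)c(=O)c2c1O | intermediate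
23 | Kanzonol L, 5,7-dihydroxy-3-(5-hydroxy-2,2-dimethyl-2H-chromen-8-yl)-6,8-bis(3-methylbut-2-en-1-yl)-4H-chromen-4-one | CC(C)=CCc1c(O)c(CC=C(C)C)c2occ(-c3ccc(O)c4c3OC(C)(C)C=C4)c(=O)c2c1O | target

**Step count**
Total: 10 steps. Longest linear sequence: 8 steps (steps 3 to 10, from 4-bromoresorcinol); the ring A branch contributes steps 1 and 2.

**Steps most likely to fail**

Step 10. The catalyst may be tied up by the ortho-hydroxyl groups, the exchange may stall after one allyl group has reacted, or ruthenium hydride may move the remaining allyl double bond into conjugation before it is exchanged. The fallback sets out from 19 and masks the phenols before metathesis. Acetylation (Ac2O, pyridine, DMAP) should give 6,8-diallyl isoflavone triacetate F1. Cross-metathesis of F1 with 2-methyl-2-butene under the same ruthenium catalyst, now on a substrate that cannot chelate, should give Kanzonol L triacetate F2. Methanolysis of F2 with K2CO3 in MeOH at 0 °C, a non-acidic deprotection that cannot cyclise the prenyl groups onto the phenols, returns to the route at 23.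

Step 8. The O5 allyl group, peri to the carbonyl, may migrate sluggishly; a first shift of the O7 allyl group to C6 would force the second through a slower para pathway; and the new ortho-allyl phenols may add thermally across their own alkenes. The fallback sets out from 3 and moves both allyl groups to carbon before the chromone exists.
- Heating 3 in PhNEt2 at 200 °C should give 1-(3,5-diallyl-2,4,6-trihydroxyphenyl)ethanone F3.
- MOMCl and i-Pr2NEt in CH2Cl2 should protect the two non-chelated hydroxyls to give 1-[3,5-diallyl-2-hydroxy-4,6-bis(methoxymethoxy)phenyl]ethanone F4.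
- N,N-Dimethylformamide dimethyl acetal should give the dimethylamino enone F5, which is treated without isolation with I2 and pyridine in CHCl3 to give 6,8-diallyl-3-iodo-5,7-bis(methoxymethoxy)-4H-chromen-4-one F6.
- Suzuki–Miyaura coupling of F6 with 14 (PdCl2(dppf), Na2CO3, dioxane/H2O) should give the bis(methoxymethyl) ether of the silylated diallyl isoflavone F7.
- Dilute HCl in MeOH at 40 °C cleaves the two acetals, which the allyl groups, ring D and the aryl silyl ether should survive, and returns to the route at 18.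

Step 7. Zerovalent palladium may ionise the aryl allyl ethers and strip the allyl groups, and the electron-rich ortho-alkoxy boronate may lose boron to protonation before it transmetalates. The fallback sets out from 6 and carries out the sigmatropic shift before the coupling, so that palladium never meets an O-allyl group. Heating 6 in 1,2-dichlorobenzene at 180 °C should give 6,8-diallyl-5,7-dihydroxy-3-iodo-4H-chromen-4-one F8. Suzuki–Miyaura coupling of F8 as its phenoxide with 14 (PdCl2(dppf), excess Na2CO3, dioxane/H2O) returns to the route at 18.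

**Further compounds**
F1 | step 10 | 6,8-diallyl-3-(5-acetoxy-2,2-dimethyl-2H-chromen-8-yl)-4-oxo-4H-chromene-5,7-diyl diacetate | C=CCc1c(OC(C)=O)c(CC=C)c2occ(-c3ccc(OC(C)=O)c4c3OC(C)(C)C=C4)c(=O)c2c1OC(C)=O
F2 | step 10 | Kanzonol L triacetate | CC(C)=CCc1c(OC(C)=O)c(CC=C(C)C)c2occ(-c3ccc(OC(C)=O)c4c3OC(C)(C)C=C4)c(=O)c2c1OC(C)=O
F3 | step 8 | 1-(3,5-diallyl-2,4,6-trihydroxyphenyl)ethanone | CC(=O)c1c(O)c(CC=C)c(O)c(CC=C)c1O
F4 | step 8 | 1-[3,5-diallyl-2-hydroxy-4,6-bis(methoxymethoxy)phenyl]ethanone | CC(=O)c1c(O)c(CC=C)c(OCOC)c(CC=C)c1OCOC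
F5 | step 8 | (E)-1-[3,5-diallyl-2-hydroxy-4,6-bis(methoxymethoxy)phenyl]-3-(dimethylamino)prop-2-en-1-one | CN(C)/C=C/C(=O)c1c(O)c(CC=C)c(OCOC)c(CC=C)c1OCOC
F6 | step 8 | 6,8-diallyl-3-iodo-5,7-bis(methoxymethoxy)-4H-chromen-4-one | O=c1c(I)coc2c(CC=C)c(OCOC)c(CC=C)c(OCOC)c12
F7 | step 8 | 6,8-diallyl-5,7-bis(methoxymethoxy)-3-{2,2-dimethyl-5-[(triisopropylsilyl)oxy]-2H-chromen-8-yl}-4H-chromen-4-one | O=c1c(-c2ccc(O[Si](C(C)C)(C(C)C)C(C)C)c3C=CC(C)(C)Oc23)coc2c(CC=C)c(OCOC)c(CC=C)c(OCOC)c12
F8 | step 7 | 6,8-diallyl-5,7-dihydroxy-3-iodo-4H-chromen-4-one | O=c1c(I)coc2c(CC=C)c(O)c(CC=C)c(O)c12
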